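**Retrosynthetic overview**
1. Target ⇒ acylation of a 9β-hydroxy-8-ketone; the 9β-OH/10β-H pair comes from Rubottom oxidation of a C8–C9 silyl enol ether made by copper hydride 1,4-hydrosilylation of a Δ9-en-8-one.
2. C7 isopropenyl ⇒ acetone aldol condensation at C7 of the enone, then deconjugative kinetic protonation (sets C7).
3. Key disconnection, C3–O (with C4–H) ⇒ anti-Markovnikov, diastereoselective photoredox hydroacyloxylation of the C3=C4 alkene of a bicyclic dienone with 3-methylbut-2-enoic acid (new step; sets C3 and C4).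
4. Dienone ⇒ (S)-Wieland–Miescher ketone by chemoselective Wittig methylenation and alkene isomerisation.
5. Rings: ring A is bought as 2-methylcyclohexane-1,3-dione; ring B is closed once, by an organocatalytic Robinson annulation with methyl vinyl ketone that sets C5.

Convention: locants follow eremophilane numbering (C5 angular methyl carbon, C4 CHMe, C3 and C9 oxygenated, C8 ketone, C7 isopropenyl carbon, C10 ring-fusion CH); β is the face of the C5 methyl, α the opposite face.
Assumption: the target SMILES is read as (3R,4R,5R,7R,9R,10S), i.e. 3α,9β-diester, 4β-methyl, 7β-isopropenyl, 10β-H (cis-decalin); reagents and catalysts named under Conditions are bought.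

**Route**

Step 1
Reactants: 1 2-methylcyclohexane-1,3-dione; 2 but-3-en-2-one (methyl vinyl ketone)
Product: 4 (S)-8a-methyl-3,4,8,8a-tetrahydronaphthalene-1,6(2H,7H)-dione ((S)-Wieland–Miescher ketone), via triketone 3 (not isolated)
Conditions: Et3N (1 mol %), neat, 25 °C; then N-tosyl-(Sa)-binam-L-prolinamide (2 mol %), PhCO2H (0.5 mol %), neat, 25 °C
Reagents that add atoms: none
Why: Michael addition followed by an enamine-mediated intramolecular aldol condensation (Hajos–Parrish–Eder–Sauer–Wiechert form of the Robinson annulation) closes ring B, and the L-prolinamide enamine selects one of the two enantiotopic ring carbonyls, which sets the quaternary carbon (C5 of the target) as S; one recrystallisation raises the ee.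

Step 2
Reactants: 4 (S)-Wieland–Miescher ketone
Product: 6 (R)-4a-methyl-5-methylidene-4,4a,5,6,7,8-hexahydronaphthalen-2(3H)-one, via potassium dienolate 5 (not isolated)
Conditions: KOtBu (3.5 equiv), Ph3PCH3Br (2.5 equiv), toluene, 25 → 80 °C; then 1 M HCl, THF, 25 °C
Reagents that add atoms: methyltriphenylphosphonium bromide, C[P+](c1ccccc1)(c1ccccc1)c1ccccc1.[Br-]
Why: Wittig methylenation in which KOtBu first converts the enone into its extended potassium dienolate, which is inert to the ylide (the same in situ masking that lets the 17-ketone of androst-4-ene-3,17-dione be olefinated alone), so only the saturated neopentyl ketone reacts and the acidic work-up reprotonates and reconjugates the enone; no stereocentre is formed and the quaternary centre cannot epimerise.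

Step 3
Reactants: 6 (R)-4a-methyl-5-methylidene-4,4a,5,6,7,8-hexahydronaphthalen-2(3H)-one
Product: 7 (R)-4a,5-dimethyl-4,4a,7,8-tetrahydronaphthalen-2(3H)-one
Conditions: RhCl3·3H2O (5 mol %), EtOH, 80 °C
Reagents that add atoms: none
Why: Rhodium hydride addition–elimination (alkene isomerisation) moves the exocyclic 1,1-disubstituted alkene into the ring to the more stable trisubstituted C3=C4 position, the only one open because C5 is quaternary; the enone and the stereocentre are untouched.

Step 4
Reactants: 7 (R)-4a,5-dimethyl-4,4a,7,8-tetrahydronaphthalen-2(3H)-one; 8 3-methylbut-2-enoic acid (senecioic acid)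
Product: 9 (1R,2R,8aR)-1,8a-dimethyl-6-oxo-1,2,3,4,6,7,8,8a-octahydronaphthalen-2-yl 3-methylbut-2-enoate (3α-acyloxy 4β-methyl enone)
Conditions: 9-mesityl-3,6-di-tert-butyl-10-phenylacridinium tetrafluoroborate (5 mol %), PhSH (20 mol %), 2,6-lutidine (25 mol %), 8 (5 equiv), 1,2-dichloroethane, 450 nm LEDs, 25 °C
Reagents that add atoms: none
Why: Proposed new method: a diastereoselective anti-Markovnikov hydroacyloxylation of an endocyclic trisubstituted alkene that sits next to a quaternary stereocentre in an enone-bearing bicycle, with a conjugated acid as the oxygen nucleophile (none of these features has been shown); the excited acridinium oxidises only the electron-rich C3=C4 alkene to its radical cation (the enone and senecioyl alkenes are too electron-poor), the carboxylate adds reversibly to the less substituted C3 so that the C–O bond settles equatorial on the α face (a β bond would be 1,3-diaxial to the C5 methyl), and the tertiary C4 radical takes a hydrogen atom from PhSH along the axial α trajectory anti to the neighbouring axial C5 methyl, which puts the C4 methyl β (cis to the C5 methyl, trans to oxygen) and sets C3 and C4 as R,R, while the thiyl radical is reduced by the acridinyl radical to close both cycles; closest known reaction type: acridinium/thiol photoredox anti-Markovnikov addition of carboxylic acids to styrenes and simple trisubstituted alkenes.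

Step 5
Reactants: 9 3α-acyloxy 4β-methyl enone; 10 acetone
Product: 13 (1R,2R,8aR)-1,8a-dimethyl-6-oxo-7-(propan-2-ylidene)-1,2,3,4,6,7,8,8a-octahydronaphthalen-2-yl 3-methylbut-2-enoate, via lithium aldolate 11 (not isolated), via tertiary mesylate 12 (not isolated)
Conditions: LiN(SiMe3)2 (1.1 equiv), THF, −78 °C; 10 (5 equiv), −78 °C; MeSO2Cl (2 equiv), −78 → 0 °C; DBU (3 equiv), 0 → 25 °C
Reagents that add atoms: none
Why: Aldol condensation: kinetic deprotonation gives the cross-conjugated lithium enolate at C7 (the silylamide is too weak and hindered to touch the ester), addition to acetone gives the tertiary aldolate, and mesylation followed by E1cB elimination gives the conjugated isopropylidene; C7 becomes sp2, so no stereocentre is at stake.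

Step 6
Reactants: 13 isopropylidene dienone
Product: 15 (1R,2R,7R,8aR)-1,8a-dimethyl-6-oxo-7-(prop-1-en-2-yl)-1,2,3,4,6,7,8,8a-octahydronaphthalen-2-yl 3-methylbut-2-enoate (7β-isopropenyl dienone), via lithium trienolate 14 (not isolated)
Conditions: LiN(iPr)2 (1.1 equiv), THF–DMPU, −78 °C; then inverse quench into AcOH (5 equiv), THF, −78 °C
Reagents that add atoms: none
Why: Deconjugative kinetic protonation: with no α′ hydrogen left, the amide removes a γ hydrogen from the isopropylidene methyl syn to the ketone (several pKa units more acidic than the ester γ position), and the extended enolate is protonated at its α carbon C7 on the α face, anti to the pseudoaxial C5 methyl, so H-7 is α and the isopropenyl group β (7R).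

Step 7
Reactants: 15 7β-isopropenyl dienone
Product: 16 8-[dimethyl(phenyl)silyloxy]-10βH-eremophila-8,11-dien-3α-yl 3-methylbut-2-enoate (cis-decalin; 4β-methyl; 7β-isopropenyl)
Conditions: Cu(OAc)2·H2O (5 mol %), 1,2-bis(diphenylphosphino)benzene (5 mol %), PhMe2SiH (1.5 equiv), toluene, 0 → 25 °C
Reagents that add atoms: dimethylphenylsilane, C[SiH](C)c1ccccc1
Why: Copper hydride catalysed 1,4-hydrosilylation in which hydride adds to C10 on the face syn to the angular methyl (the face cuprates take on 10-methyl-1(9)-octal-2-ones to give cis-fused decalones, here reinforced because ring A shields the α face), giving the 10β-H cis-decalin and trapping the enolate regiospecifically as the C8–C9 silyl enol ether; the conditions are non-basic, so C7 holds, and the isopropenyl group and the β,β-disubstituted enoate are not reduced.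

Step 8
Reactants: 16 cis-fused silyl enol ether
Product: 19 (3R,4R,5R,7R,9R,10S)-9-hydroxy-8-oxoeremophil-11-en-3-yl 3-methylbut-2-enoate (9β-hydroxy ketone), via silyloxy epoxide 17 (not isolated), via silyloxy ketone 18 (not isolated)
Conditions: mCPBA (1.05 equiv), CH2Cl2, −40 °C; then AcOH–THF–H2O, 25 °C
Reagents that add atoms: 3-chloroperbenzoic acid (mCPBA), OOC(=O)c1cccc(Cl)c1
Why: Rubottom oxidation: the peracid epoxidises the electron-rich silyl enol ether (much faster than the 1,1-disubstituted or conjugated alkenes) on the convex β face of the cis-decalin, the epoxide opens with 1,4-silyl shift to the silyloxy ketone and mild acid frees the alcohol, giving the equatorial 9β-hydroxyl (9R), which is also the thermodynamic epimer.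

Step 9
Reactants: 19 9β-hydroxy ketone; 8 3-methylbut-2-enoic acid
Product: 20 (3R,4R,5R,7R,9R,10S)-8-oxoeremophil-11-ene-3,9-diyl bis(3-methylbut-2-enoate) (CNP0264508.1)
Conditions: 8 (1.5 equiv), DCC (1.6 equiv), DMAP (0.1 equiv), CH2Cl2, 0 → 25 °C
Reagents that add atoms: none
Why: Steglich esterification of the secondary α-ketol, which avoids the vinylketene pathway that deconjugates 3-methylbut-2-enoyl chloride under amine bases; no stereocentre is touched, and C7 and C9 already carry their thermodynamically preferred equatorial groups.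

**Compound list**
1 | 2-methylcyclohexane-1,3-dione | CC1C(=O)CCCC1=O | starting material
2 | but-3-en-2-one (methyl vinyl ketone) | CC(=O)C=C | starting material
3 | 2-methyl-2-(3-oxobutyl)cyclohexane-1,3-dione (triketone; not isolated) | CC(=O)CCC1(C)C(=O)CCCC1=O | intermediate
4 | (S)-8a-methyl-3,4,8,8a-tetrahydronaphthalene-1,6(2H,7H)-dione ((S)-Wieland–Miescher ketone) | O=C1CC[C@@]2(C)C(CCCC2=O)=C1 | intermediate
5 | potassium dienolate of 4 (O–C8=C9–C10=C1; not isolated) | [K+].[O-]C1=CC2=CCCC(=O)[C@@]2(C)CC1 | intermediate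
6 | (R)-4a-methyl-5-methylidene-4,4a,5,6,7,8-hexahydronaphthalen-2(3H)-one | O=C1CC[C@@]2(C)C(CCCC2=C)=C1 | intermediate
7 | (R)-4a,5-dimethyl-4,4a,7,8-tetrahydronaphthalen-2(3H)-one | O=C1CC[C@@]2(C)C(CCC=C2C)=C1 | intermediate
8 | 3-methylbut-2-enoic acid (senecioic acid) | CC(C)=CC(=O)O | starting material
9 | (1R,2R,8aR)-1,8a-dimethyl-6-oxo-1,2,3,4,6,7,8,8a-octahydronaphthalen-2-yl 3-methylbut-2-enoate | O=C1CC[C@@]2(C)C(CC[C@@H](OC(=O)C=C(C)C)[C@@H]2C)=C1 | intermediate
10 | acetone | CC(C)=O | starting material
11 | lithium aldolate: 7α-(2-oxidopropan-2-yl) derivative of 9 (not isolated) | [Li+].CC(C)([O-])[C@@H]1C[C@@]2(C)C(CC[C@@H](OC(=O)C=C(C)C)[C@@H]2C)=CC1=O | intermediate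
12 | tertiary mesylate: 7α-[2-(methanesulfonyloxy)propan-2-yl] derivative of 9 (not isolated) | CC(C)(OS(C)(=O)=O)[C@@H]1C[C@@]2(C)C(CC[C@@H](OC(=O)C=C(C)C)[C@@H]2C)=CC1=O | intermediate
13 | (1R,2R,8aR)-1,8a-dimethyl-6-oxo-7-(propan-2-ylidene)-1,2,3,4,6,7,8,8a-octahydronaphthalen-2-yl 3-methylbut-2-enoate | CC(C)=C1C[C@@]2(C)C(CC[C@@H](OC(=O)C=C(C)C)[C@@H]2C)=CC1=O | intermediate
14 | lithium trienolate of 13 (CH2=C11–C7=C8–O with C9=C10 retained; not isolated) | [Li+].C=C(C)C=1C[C@@]2(C)C(CC[C@@H](OC(=O)C=C(C)C)[C@@H]2C)=CC=1[O-] | intermediate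
15 | (1R,2R,7R,8aR)-1,8a-dimethyl-6-oxo-7-(prop-1-en-2-yl)-1,2,3,4,6,7,8,8a-octahydronaphthalen-2-yl 3-methylbut-2-enoate | C=C(C)[C@H]1C[C@@]2(C)C(CC[C@@H](OC(=O)C=C(C)C)[C@@H]2C)=CC1=O | intermediate
16 | 8-[dimethyl(phenyl)silyloxy]-10βH-eremophila-8,11-dien-3α-yl 3-methylbut-2-enoate (4β-methyl; 7β-isopropenyl) | C=C(C)[C@H]1C[C@@]2(C)[C@H](CC[C@@H](OC(=O)C=C(C)C)[C@@H]2C)C=C1O[Si](C)(C)c1ccccc1 | intermediate
17 | 8β,9β-epoxide of 16 (8α-silyloxy; not isolated) | C=C(C)[C@H]1C[C@@]2(C)[C@H](CC[C@@H](OC(=O)C=C(C)C)[C@@H]2C)[C@H]3O[C@@]13O[Si](C)(C)c1ccccc1 | intermediate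
18 | 9β-[dimethyl(phenyl)silyloxy]-8-oxo-10βH-eremophil-11-en-3α-yl 3-methylbut-2-enoate (not isolated) | C=C(C)[C@H]1C[C@@]2(C)[C@H](CC[C@@H](OC(=O)C=C(C)C)[C@@H]2C)[C@@H](O[Si](C)(C)c3ccccc3)C1=O | intermediate
19 | (3R,4R,5R,7R,9R,10S)-9-hydroxy-8-oxoeremophil-11-en-3-yl 3-methylbut-2-enoate | C=C(C)[C@H]1C[C@@]2(C)[C@H](CC[C@@H](OC(=O)C=C(C)C)[C@@H]2C)[C@@H](O)C1=O | intermediate
20 | (3R,4R,5R,7R,9R,10S)-8-oxoeremophil-11-ene-3,9-diyl bis(3-methylbut-2-enoate) (CNP0264508.1) | C=C(C)[C@H]1C[C@@]2(C)[C@H](CC[C@@H](OC(=O)C=C(C)C)[C@@H]2C)[C@@H](OC(=O)C=C(C)C)C1=O | target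

**Step count and risks**
Total steps: 9. Longest linear sequence: 9.

The three steps most likely to fail:

Step 4 (the proposed new hydroacyloxylation). Risks are the face of C–O bond formation at C3, allylic deprotonation of the radical cation, and oxidation of the carboxylate. The fallback uses known chemistry, sets out from 7 and comes back at 9. The enone carbonyl of 7 is masked with ethane-1,2-dithiol and TsOH·H2O in AcOH as the dienone dithiolane F3 (the alkene stays at C9=C10). Hydroboration with BH3·THF at 0 °C and oxidation with NaBO3·4H2O adds H and OH syn across C3=C4 from the α face opposite the C5 methyl, giving the 3α-hydroxy-4β-methyl dithiolane F4; the C9=C10 alkene is shielded by the neighbouring spiro-dithiolane. MeI and CaCO3 in aqueous MeCN unmask the hydroxy enone F5. DCC/DMAP esterification with 8 gives 9.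

Step 6 (deconjugative kinetic protonation). Risks are γ-deprotonation at C1 instead of the methyl group, the α/γ protonation ratio, the face of protonation, and competing deprotonation of the ester. The fallback sets out from 9 and comes back at the target 20. It forms the C7–C11 bond on the cis-decalin, where the carbon electrophile itself enters from the convex β face. Copper hydride 1,4-hydrosilylation of 9 under the conditions of step 7 gives the cis-fused silyl enol ether F6. Rubottom oxidation (mCPBA, then aqueous AcOH) gives the 9β-hydroxy ketone F7. LiN(SiMe3)2 (2.2 equiv) forms the 9-alkoxide and then the C7 enolate (the alkoxide blocks enolisation toward C9), and acetone adds to give the 7β-(2-hydroxypropan-2-yl) diol F8. DCC/DMAP with 8 acylates only the secondary 9-hydroxyl to give the diester carbinol F9. Dehydration of the tertiary alcohol with methyl N-(triethylammoniumsulfonyl)carbamate (Burgess reagent) in toluene at 50 °C gives 20.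

Step 2 (chemoselective Wittig). Risks are incomplete masking of the enone as its dienolate and slow olefination of the neopentyl ketone. The fallback sets out from 4 and comes back at 6. Ethane-1,2-dithiol and TsOH·H2O in AcOH protect only the enone carbonyl as the enone dithiolane F1. Wittig methylenation of the one remaining ketone (Ph3PCH3Br, KOtBu, toluene, 90 °C) gives the methylidene dithiolane F2. MeI and CaCO3 in aqueous MeCN return 6.

**Further compounds**
F1 | step 2 | enone-carbonyl 1,3-dithiolane of (S)-Wieland–Miescher ketone (C4 ketone free; C9=C10 retained) | S1CCSC12CC[C@@]3(C)C(CCCC3=O)=C2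
F2 | step 2 | enone-carbonyl 1,3-dithiolane of 6 (4-methylidene) | S1CCSC12CC[C@@]3(C)C(CCCC3=C)=C2
F3 | step 4 | enone-carbonyl 1,3-dithiolane of 7 (C3=C4 and C9=C10 alkenes) | S1CCSC12CC[C@@]3(C)C(CCC=C3C)=C2
F4 | step 4 | 3α-hydroxy-4β-methyl dithiolane (hydroboration product of F3) | S1CCSC12CC[C@@]3(C)C(CC[C@@H](O)[C@@H]3C)=C2
F5 | step 4 | (4aR,5R,6R)-6-hydroxy-4a,5-dimethyl-4,4a,5,6,7,8-hexahydronaphthalen-2(3H)-one | O=C1CC[C@@]2(C)C(CC[C@@H](O)[C@@H]2C)=C1
F6 | step 6 | cis-fused C8–C9 dimethyl(phenyl)silyl enol ether from 9 (10β-H; C7 unsubstituted) | C1C[C@@]2(C)[C@H](CC[C@@H](OC(=O)C=C(C)C)[C@@H]2C)C=C1O[Si](C)(C)c1ccccc1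
F7 | step 6 | 9β-hydroxy-8-oxo cis-decalin 3α-(3-methylbut-2-enoate) (C7 unsubstituted) | C1C[C@@]2(C)[C@H](CC[C@@H](OC(=O)C=C(C)C)[C@@H]2C)[C@@H](O)C1=O
F8 | step 6 | 7β-(2-hydroxypropan-2-yl)-9β-hydroxy-8-oxo cis-decalin 3α-(3-methylbut-2-enoate) | CC(C)(O)[C@H]1C[C@@]2(C)[C@H](CC[C@@H](OC(=O)C=C(C)C)[C@@H]2C)[C@@H](O)C1=O
F9 | step 6 | 7β-(2-hydroxypropan-2-yl)-8-oxo cis-decalin 3α,9β-bis(3-methylbut-2-enoate) | CC(C)(O)[C@H]1C[C@@]2(C)[C@H](CC[C@@H](OC(=O)C=C(C)C)[C@@H]2C)[C@@H](OC(=O)C=C(C)C)C1=O
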